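**Retrosynthetic overview** (drimane numbering: ring A = C1–C5, C10; ring B = C5–C10; C11 on C9, C12 on C8; the C10 methyl is β)
- The plan rests on ring B (C5–C10), a cyclohexenone. Its C6 oxygen, the fusion bond C5–C10 and the bond C8–C9 are the imprint of a 2-silyloxydiene C5=C6–C7=C8 and a Z enoyl dienophile C9=C10 (carbonyl C11) joined through C1–C4.
- Late disconnections: C3 isovalerate (acylation), C11–O aryl ether to isofraxidin (Mitsunobu), 3α-OH from a C3 ketone (bulky hydride), C7=C8 from the C6 silyl enol ether (Saegusa), C11 alcohol from the imide.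
- Key disconnection: an intramolecular (4+2) addition of the silyloxytriene imide makes C5–C10 and C8–C9 and closes rings A and B in the same step; the coumarin is brought in intact afterwards.
- The triene comes from a Z enoate (Me2CuLi syn addition to a 2-ynoate), a C3 ketone masked as dioxolane (Grignard addition, oxidation), and a diene built by alkene cleavage, propenyl addition, oxidation and α′ silylation.

Key step: step 13

Assumption: facial control is taken to follow the bidentate aluminium chelate of the N-enoyl oxazolidinone (enoyl s-cis, diene adding anti to the 4-benzyl group); on that model the (R)-auxiliary gives the C9/C10 configuration of the target, so (R)-4-benzyl-2-oxazolidinone is used.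

**Route**

Step 1
Reactants: 1 2,2-dimethylpent-4-enal; 2 (4-bromobut-1-yn-1-yl)trimethylsilane
Product: 4 rac-6,6-dimethyl-1-(trimethylsilyl)non-8-en-1-yn-5-ol, via Grignard reagent 3 (not isolated)
Conditions: Mg, THF, rt; then 1, 0 °C; aq. NH4Cl
Reagents that add atoms: none
Why: Grignard addition of the homopropargyl magnesium reagent to the neopentyl aldehyde forms the C2–C3 bond, and the racemic carbinol centre is removed in step 2.

Step 2
Reactants: 4 rac-6,6-dimethyl-1-(trimethylsilyl)non-8-en-1-yn-5-ol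
Product: 5 6,6-dimethyl-1-(trimethylsilyl)non-8-en-1-yn-5-one
Conditions: DMP, NaHCO3, CH2Cl2, rt
Reagents that add atoms: none
Why: Dess–Martin oxidation of the secondary alcohol gives the C3 ketone without touching the alkene or the silyl alkyne.

Step 3
Reactants: 5 6,6-dimethyl-1-(trimethylsilyl)non-8-en-1-yn-5-one
Product: 6 2-(2-methylpent-4-en-2-yl)-2-[4-(trimethylsilyl)but-3-yn-1-yl]-1,3-dioxolane
Conditions: ethylene glycol, TsOH·H2O (cat.), toluene, reflux, Dean–Stark
Reagents that add atoms: ethylene glycol, OCCO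
Why: Acid-catalysed ketalisation with azeotropic removal of water masks C3, which must stay inert through the later silylation, Lewis acid and hydride steps.

Step 4
Reactants: 6 2-(2-methylpent-4-en-2-yl)-2-[4-(trimethylsilyl)but-3-yn-1-yl]-1,3-dioxolane
Product: 7 2-(but-3-yn-1-yl)-2-(2-methylpent-4-en-2-yl)-1,3-dioxolane
Conditions: K2CO3 (cat.), MeOH, rt
Reagents that add atoms: none
Why: Base-catalysed methanolysis of the alkynyl C–Si bond (protodesilylation) frees the terminal alkyne while the ketal is stable to base.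

Step 5
Reactants: 7 2-(but-3-yn-1-yl)-2-(2-methylpent-4-en-2-yl)-1,3-dioxolane
Product: 9 ethyl 5-[2-(2-methylpent-4-en-2-yl)-1,3-dioxolan-2-yl]pent-2-ynoate, via lithium acetylide 8 (not isolated)
Conditions: n-BuLi, THF, −78 °C; ClCO2Et, −78 → 0 °C
Reagents that add atoms: ethyl chloroformate, CCOC(=O)Cl
Why: Deprotonation of the terminal alkyne and C-acylation of the acetylide by the chloroformate installs C11 as the 2-ynoate.

Step 6
Reactants: 9 ethyl 5-[2-(2-methylpent-4-en-2-yl)-1,3-dioxolan-2-yl]pent-2-ynoate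
Product: 11 ethyl (Z)-3-methyl-5-[2-(2-methylpent-4-en-2-yl)-1,3-dioxolan-2-yl]pent-2-enoate, via alkenylcuprate adduct 10 (not isolated)
Conditions: Me2CuLi (from CuI, MeLi), THF, −78 °C; MeOH at −78 °C, then aq. NH4Cl
Reagents that add atoms: lithium dimethylcuprate, [Li+].C[Cu-]C
Why: Syn carbocupration of the 2-ynoate and protonation of the alkenylcopper at −78 °C with retention put the new C10 methyl trans to the ester, which is the Z enoate with the chain cis to C11.

Step 7
Reactants: 11 ethyl (Z)-3-methyl-5-[2-(2-methylpent-4-en-2-yl)-1,3-dioxolan-2-yl]pent-2-enoate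
Product: 12 (Z)-3-methyl-5-[2-(2-methylpent-4-en-2-yl)-1,3-dioxolan-2-yl]pent-2-enoic acid
Conditions: LiOH, THF/MeOH/H2O, 45 °C; then 1 M HCl to pH 4, 0 °C
Reagents that add atoms: lithium hydroxide, [Li+].[OH-]
Why: Saponification of the hindered enoate, in which the Z alkene has no easy path to isomerise under hydroxide and the dioxolane survives the brief cold acidification.

Step 8
Reactants: 12 (Z)-3-methyl-5-[2-(2-methylpent-4-en-2-yl)-1,3-dioxolan-2-yl]pent-2-enoic acid; 13 (R)-4-benzyl-2-oxazolidinone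
Product: 16 (R)-4-benzyl-3-[(Z)-3-methyl-5-[2-(2-methylpent-4-en-2-yl)-1,3-dioxolan-2-yl]pent-2-enoyl]oxazolidin-2-one, via mixed pivalic anhydride 14 (not isolated), via lithiated oxazolidinone 15 (not isolated)
Conditions: PivCl, Et3N, THF, −20 °C; then 15 (from 13, n-BuLi, THF, −78 °C), −78 → 0 °C; aq. NH4Cl
Reagents that add atoms: none
Why: Evans N-acylation, in which the lithiated oxazolidinone attacks the less hindered enoyl carbonyl of the mixed anhydride at low temperature so that the Z geometry is kept.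

Step 9
Reactants: 16 (R)-4-benzyl-3-[(Z)-3-methyl-5-[2-(2-methylpent-4-en-2-yl)-1,3-dioxolan-2-yl]pent-2-enoyl]oxazolidin-2-one
Product: 18 (R)-4-benzyl-3-[(Z)-3-methyl-5-[2-(2-methyl-4-oxobutan-2-yl)-1,3-dioxolan-2-yl]pent-2-enoyl]oxazolidin-2-one, via vicinal diol 17 (not isolated)
Conditions: OsO4 (cat.), NaIO4, 2,6-lutidine, dioxane/H2O, rt
Reagents that add atoms: sodium periodate (its oxygen reaches the product through catalytic OsO4), [Na+].[O-]I(=O)(=O)=O
Why: Lemieux–Johnson cleavage, in which OsO4 dihydroxylates the electron-rich monosubstituted alkene much faster than the electron-poor enoyl alkene and periodate cleaves the diol to the C6 aldehyde.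

Step 10
Reactants: 18 (R)-4-benzyl-3-[(Z)-3-methyl-5-[2-(2-methyl-4-oxobutan-2-yl)-1,3-dioxolan-2-yl]pent-2-enoyl]oxazolidin-2-one; 19 (E)-1-bromoprop-1-ene
Product: 21 (R)-4-benzyl-3-[(Z)-5-[2-[(E)-4-hydroxy-2-methylhept-5-en-2-yl]-1,3-dioxolan-2-yl]-3-methylpent-2-enoyl]oxazolidin-2-one (both C6 carbinol epimers), via propenylchromium dichloride 20 (not isolated)
Conditions: CrCl2, NiCl2 (cat.), DMF, rt
Reagents that add atoms: none
Why: Nozaki–Hiyama–Kishi coupling, in which the alkenylchromium species adds only to the aldehyde (imide and ketal untouched) with retention of the E geometry, and the two carbinol epimers converge in step 11.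

Step 11
Reactants: 21 (R)-4-benzyl-3-[(Z)-5-[2-[(E)-4-hydroxy-2-methylhept-5-en-2-yl]-1,3-dioxolan-2-yl]-3-methylpent-2-enoyl]oxazolidin-2-one
Product: 22 (R)-4-benzyl-3-[(Z)-3-methyl-5-[2-[(E)-2-methyl-4-oxohept-5-en-2-yl]-1,3-dioxolan-2-yl]pent-2-enoyl]oxazolidin-2-one
Conditions: DMP, NaHCO3, CH2Cl2, 0 °C → rt
Reagents that add atoms: none
Why: Buffered Dess–Martin oxidation of the allylic alcohol gives the E enone (C6 ketone, C7=C8) under conditions that leave the ketal and imide alone.

Step 12
Reactants: 22 (R)-4-benzyl-3-[(Z)-3-methyl-5-[2-[(E)-2-methyl-4-oxohept-5-en-2-yl]-1,3-dioxolan-2-yl]pent-2-enoyl]oxazolidin-2-one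
Product: 23 (R)-4-benzyl-3-[(Z)-5-[2-[(3Z,5E)-4-(tert-butyldimethylsilyloxy)-2-methylhepta-3,5-dien-2-yl]-1,3-dioxolan-2-yl]-3-methylpent-2-enoyl]oxazolidin-2-one
Conditions: TBSOTf, Et3N, CH2Cl2, −78 → 0 °C
Reagents that add atoms: tert-butyldimethylsilyl trifluoromethanesulfonate, CC(C)(C)[Si](C)(C)OS(=O)(=O)C(F)(F)F
Why: Soft enolisation of the enone on its α′ side (silyl triflate/amine) gives the cross-conjugated 2-silyloxydiene, the Z enol ether being expected because the quaternary C4 avoids the vinyl group, while the imide is not enolised under these conditions.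

Step 13
Reactants: 23 (R)-4-benzyl-3-[(Z)-5-[2-[(3Z,5E)-4-(tert-butyldimethylsilyloxy)-2-methylhepta-3,5-dien-2-yl]-1,3-dioxolan-2-yl]-3-methylpent-2-enoyl]oxazolidin-2-one
Product: 24 (R)-4-benzyl-3-[6-(tert-butyldimethylsilyloxy)-3,3-(ethylenedioxy)-9βH-drim-6-en-11-oyl]oxazolidin-2-one (trans-fused; 5α-H; 8β-CH3; 10β-CH3; C11 α)
Conditions: Me2AlCl (1.5 equiv), CH2Cl2, −78 → −30 °C; cold aq. NaHCO3/Rochelle salt
Reagents that add atoms: none
Why: Me2AlCl in excess binds both imide carbonyls, locks the enoyl group s-cis and lowers its LUMO, so that the nucleophilic diene terminus C5 bonds to the β-carbon C10 while C9 bonds to C8 in a suprafacial, asynchronous (4+2) addition whose ionic limit is a Mukaiyama–Michael/Michael sequence that regenerates the C6 silyl enol ether. The closest known reaction type is the Lewis-acid-promoted type 1 intramolecular Diels–Alder reaction of 1,7,9-decatrienes with N-enoyl oxazolidinone dienophiles, together with intramolecular double Michael reactions of 2-silyloxydienes. Ring B is closed by the cycloaddition itself through C5–C10 and C8–C9, and ring A is closed through the four-carbon tether C1–C4 as C5–C10 forms (6-exo at the enoyl acceptor, ring B then 6-endo if the bonds form one after the other). C10 and C9 are set together by the dienophile face left open in the chelate (the benzyl group of the R auxiliary covers the other) and by the Z geometry, which puts C11 trans to the C10 methyl, while C5 and C8 follow from the carbonyl-exo, tether-anti arrangement with a chair-like tether and from the E diene. The step needs facial selectivity (auxiliary), the correct regiochemistry (fixed by the tether and by the matched polarity of C5 and C10) and a diene that keeps its silyl group at low temperature, whereas the ring-fusion selectivity is not critical because C8 is erased in step 15 and C5 can be equilibrated in step 16.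

Step 14
Reactants: 24 (R)-4-benzyl-3-[6-(tert-butyldimethylsilyloxy)-3,3-(ethylenedioxy)-9βH-drim-6-en-11-oyl]oxazolidin-2-one
Product: 25 6-(tert-butyldimethylsilyloxy)-3,3-(ethylenedioxy)-9βH-drim-6-en-11-ol
Conditions: LiBH4, MeOH (1 equiv), THF, 0 °C → rt
Reagents that add atoms: none
Why: Reductive cleavage of the N-acyl oxazolidinone by hydride attack at the exocyclic carbonyl gives the C11 primary alcohol and returns the auxiliary, the silyl enol ether and the ketal being inert to borohydride.

Step 15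
Reactants: 25 6-(tert-butyldimethylsilyloxy)-3,3-(ethylenedioxy)-9βH-drim-6-en-11-ol
Product: 26 3,3-(ethylenedioxy)-11-hydroxy-9βH-drim-7-en-6-one
Conditions: Pd(OAc)2 (1.1 equiv), MeCN, rt → 40 °C
Reagents that add atoms: none
Why: Saegusa–Ito oxidation, in which divalent palladium turns the silyl enol ether into the C7-palladated ketone and syn β-hydride elimination can only take the C8 hydrogen, giving the C7=C8 enone and erasing the C8 stereocentre.

Step 16
Reactants: 26 3,3-(ethylenedioxy)-11-hydroxy-9βH-drim-7-en-6-one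
Product: 27 11-hydroxy-9βH-drim-7-ene-3,6-dione
Conditions: 2 M aq. HCl, THF, rt → 40 °C
Reagents that add atoms: water, O
Why: Acid hydrolysis of the dioxolane releases the C3 ketone and lets C5 (α to C6) enolise, so that any cis-fused material should converge on the more stable trans-fused 5α-H isomer, while H9 lies close to the enone plane and is not expected to exchange.

Step 17
Reactants: 27 11-hydroxy-9βH-drim-7-ene-3,6-dione
Product: 28 3α,11-dihydroxy-9βH-drim-7-en-6-one
Conditions: KBH(s-Bu)3 (2.2 equiv), THF, −78 °C; aq. NH4Cl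
Reagents that add atoms: none
Why: The bulky trialkylborohydride should reduce the saturated C3 ketone before the hindered, conjugated, β,β-disubstituted C6 enone (as in selective reductions of Wieland–Miescher-type enediones) and attack from the equatorial direction, as known for 4,4-dimethyl-3-keto terpenoids, giving the axial 3α-alcohol.

Step 18
Reactants: 28 3α,11-dihydroxy-9βH-drim-7-en-6-one; 29 isofraxidin (7-hydroxy-6,8-dimethoxycoumarin)
Product: 30 11-(6,8-dimethoxy-2-oxo-2H-chromen-7-yloxy)-3α-hydroxy-9βH-drim-7-en-6-one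
Conditions: PPh3, DIAD, THF, 0 °C → rt
Reagents that add atoms: none
Why: Mitsunobu etherification, in which the primary C11 alcohol is activated in preference to the hindered axial 3α-OH and is displaced by the acidic phenol, C11 carrying no stereocentre.

Step 19
Reactants: 30 11-(6,8-dimethoxy-2-oxo-2H-chromen-7-yloxy)-3α-hydroxy-9βH-drim-7-en-6-one
Product: 31 target, (3R,5R,9R,10R)-11-(6,8-dimethoxy-2-oxo-2H-chromen-7-yloxy)-3-(3-methylbutanoyloxy)drim-7-en-6-one (CNP0279705.1)
Conditions: 3-methylbutanoyl chloride, pyridine, DMAP (cat.), CH2Cl2, 0 °C → rt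
Reagents that add atoms: 3-methylbutanoyl chloride, CC(C)CC(Cl)=O
Why: DMAP-catalysed O-acylation of the only remaining hydroxyl proceeds with retention at C3 and leaves the enone and the coumarin lactone untouched.

**Compound list**

1 | 2,2-dimethylpent-4-enal | C=CCC(C)(C)C=O | starting material
2 | (4-bromobut-1-yn-1-yl)trimethylsilane | C[Si](C)(C)C#CCCBr | starting material
3 | [4-(trimethylsilyl)but-3-yn-1-yl]magnesium bromide (formed in situ) | C[Si](C)(C)C#CCC[Mg]Br | intermediate
4 | rac-6,6-dimethyl-1-(trimethylsilyl)non-8-en-1-yn-5-ol | C[Si](C)(C)C#CCCC(O)C(C)(C)CC=C | intermediate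
5 | 6,6-dimethyl-1-(trimethylsilyl)non-8-en-1-yn-5-one | C[Si](C)(C)C#CCCC(=O)C(C)(C)CC=C | intermediate
6 | 2-(2-methylpent-4-en-2-yl)-2-[4-(trimethylsilyl)but-3-yn-1-yl]-1,3-dioxolane | C[Si](C)(C)C#CCCC1(OCCO1)C(C)(C)CC=C | intermediate
7 | 2-(but-3-yn-1-yl)-2-(2-methylpent-4-en-2-yl)-1,3-dioxolane | C#CCCC1(OCCO1)C(C)(C)CC=C | intermediate
8 | lithium acetylide of 7 (formed in situ) | [Li]C#CCCC1(OCCO1)C(C)(C)CC=C | intermediate
9 | ethyl 5-[2-(2-methylpent-4-en-2-yl)-1,3-dioxolan-2-yl]pent-2-ynoate | CCOC(=O)C#CCCC1(OCCO1)C(C)(C)CC=C | intermediate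
10 | lithium alkenyl(methyl)cuprate from syn addition to 9 (formed in situ; Cu cis to the new methyl) | CCOC(=O)/C([Cu-]C)=C(/C)CCC1(OCCO1)C(C)(C)CC=C.[Li+] | intermediate
11 | ethyl (Z)-3-methyl-5-[2-(2-methylpent-4-en-2-yl)-1,3-dioxolan-2-yl]pent-2-enoate | CCOC(=O)/C=C(C)\CCC1(OCCO1)C(C)(C)CC=C | intermediate
12 | (Z)-3-methyl-5-[2-(2-methylpent-4-en-2-yl)-1,3-dioxolan-2-yl]pent-2-enoic acid | OC(=O)/C=C(C)\CCC1(OCCO1)C(C)(C)CC=C | intermediate
13 | (R)-4-benzyl-2-oxazolidinone | O=C1OC[C@@H](Cc2ccccc2)N1 | starting material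
14 | mixed anhydride of 12 with pivalic acid (formed in situ) | CC(C)(C)C(=O)OC(=O)/C=C(C)\CCC1(OCCO1)C(C)(C)CC=C | intermediate
15 | lithium salt of 13 (formed in situ) | O=C1OC[C@@H](Cc2ccccc2)N1[Li] | intermediate
16 | (R)-4-benzyl-3-[(Z)-3-methyl-5-[2-(2-methylpent-4-en-2-yl)-1,3-dioxolan-2-yl]pent-2-enoyl]oxazolidin-2-one | O=C1OC[C@@H](Cc2ccccc2)N1C(=O)/C=C(C)\CCC3(OCCO3)C(C)(C)CC=C | intermediate
17 | vicinal diol from 16 (formed in situ, both carbinol epimers) | O=C1OC[C@@H](Cc2ccccc2)N1C(=O)/C=C(C)\CCC3(OCCO3)C(C)(C)CC(O)CO | intermediate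
18 | (R)-4-benzyl-3-[(Z)-3-methyl-5-[2-(2-methyl-4-oxobutan-2-yl)-1,3-dioxolan-2-yl]pent-2-enoyl]oxazolidin-2-one | O=C1OC[C@@H](Cc2ccccc2)N1C(=O)/C=C(C)\CCC3(OCCO3)C(C)(C)CC=O | intermediate
19 | (E)-1-bromoprop-1-ene | C/C=C/Br | starting material
20 | (E)-prop-1-enylchromium dichloride (formed in situ) | C/C=C/[Cr](Cl)Cl | intermediate
21 | (R)-4-benzyl-3-[(Z)-5-[2-[(E)-4-hydroxy-2-methylhept-5-en-2-yl]-1,3-dioxolan-2-yl]-3-methylpent-2-enoyl]oxazolidin-2-one (both C6 carbinol epimers) | O=C1OC[C@@H](Cc2ccccc2)N1C(=O)/C=C(C)\CCC3(OCCO3)C(C)(C)CC(O)/C=C/C | intermediate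
22 | (R)-4-benzyl-3-[(Z)-3-methyl-5-[2-[(E)-2-methyl-4-oxohept-5-en-2-yl]-1,3-dioxolan-2-yl]pent-2-enoyl]oxazolidin-2-one | O=C1OC[C@@H](Cc2ccccc2)N1C(=O)/C=C(C)\CCC3(OCCO3)C(C)(C)CC(=O)/C=C/C | intermediate
23 | (R)-4-benzyl-3-[(Z)-5-[2-[(3Z,5E)-4-(tert-butyldimethylsilyloxy)-2-methylhepta-3,5-dien-2-yl]-1,3-dioxolan-2-yl]-3-methylpent-2-enoyl]oxazolidin-2-one (silyloxytriene) | O=C1OC[C@@H](Cc2ccccc2)N1C(=O)/C=C(C)\CCC3(OCCO3)C(C)(C)/C=C(O[Si](C)(C)C(C)(C)C)/C=C/C | intermediate
24 | (R)-4-benzyl-3-[6-(tert-butyldimethylsilyloxy)-3,3-(ethylenedioxy)-9βH-drim-6-en-11-oyl]oxazolidin-2-one (5α-H, 8β-CH3, 9β-H, 10β-CH3) | O=C1OC[C@@H](Cc2ccccc2)N1C(=O)[C@@H]1[C@@H](C)C=C(O[Si](C)(C)C(C)(C)C)[C@H]2C(C)(C)C3(OCCO3)CC[C@]12C | intermediate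
25 | 6-(tert-butyldimethylsilyloxy)-3,3-(ethylenedioxy)-9βH-drim-6-en-11-ol | OC[C@@H]1[C@@H](C)C=C(O[Si](C)(C)C(C)(C)C)[C@H]2C(C)(C)C3(OCCO3)CC[C@]12C | intermediate
26 | 3,3-(ethylenedioxy)-11-hydroxy-9βH-drim-7-en-6-one | OC[C@@H]1C(C)=CC(=O)[C@H]2C(C)(C)C3(OCCO3)CC[C@]12C | intermediate
27 | 11-hydroxy-9βH-drim-7-ene-3,6-dione | OC[C@@H]1C(C)=CC(=O)[C@H]2C(C)(C)C(=O)CC[C@]12C | intermediate
28 | 3α,11-dihydroxy-9βH-drim-7-en-6-one | OC[C@@H]1C(C)=CC(=O)[C@H]2C(C)(C)[C@H](O)CC[C@]12C | intermediate
29 | isofraxidin (7-hydroxy-6,8-dimethoxycoumarin) | COc1cc2ccc(=O)oc2c(OC)c1O | starting material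
30 | 11-(6,8-dimethoxy-2-oxo-2H-chromen-7-yloxy)-3α-hydroxy-9βH-drim-7-en-6-one | COc1cc2ccc(=O)oc2c(OC)c1OC[C@@H]1C(C)=CC(=O)[C@H]2C(C)(C)[C@H](O)CC[C@]12C | intermediate
31 | (3R,5R,9R,10R)-11-(6,8-dimethoxy-2-oxo-2H-chromen-7-yloxy)-3-(3-methylbutanoyloxy)drim-7-en-6-one (CNP0279705.1) | COc1cc2ccc(=O)oc2c(OC)c1OC[C@@H]1C(C)=CC(=O)[C@H]2C(C)(C)[C@H](OC(=O)CC(C)C)CC[C@]12C | target

**Totals**

Total step count: 19. Longest linear sequence: 19 steps (1 → 31).

**Steps most likely to fail**

Step 13. The Lewis acid may strip the silyl group or open the dioxolane before the hindered C5–C10 bond forms, the reaction may stall after the first bond, or facial discrimination at the β,β-disubstituted acceptor may be poor. The fallback sets out from enone 22 and replaces the cycloaddition by an anionic double Michael reaction. Kinetic α′ deprotonation with LiN(SiMe3)2 (THF, −78 → −20 °C) gives the cross-conjugated lithium dienolate, which should add to the lithium-chelated enoyl imide at C10; the resulting imide enolate then closes onto C8. Aqueous quench gives the saturated decalin C6 ketone, (R)-4-benzyl-3-[3,3-(ethylenedioxy)-6-oxo-9βH-driman-11-oyl]oxazolidin-2-one F1. TBSOTf/Et3N then enolises F1 toward C7, the only unhindered α-position, and the route is rejoined at 24.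

Step 18. Substitution at the β-branched, axial C11 by the di-ortho-substituted phenoxide may be slow, so that alkylation of the hydrazide or elimination toward an exocyclic C9=C11 dienone takes over. The fallback sets out from 28 and separates activation from displacement. Tf2O with 2,6-di-tert-butyl-4-methylpyridine (CH2Cl2, −78 °C) should sulfonylate only the primary hydroxyl to give the C11 triflate, 3α-hydroxy-6-oxo-9βH-drim-7-en-11-yl trifluoromethanesulfonate F3. This is treated directly with isofraxidin 29 and Cs2CO3 (DMF/MeCN, 0 °C → rt) in a Williamson displacement, and the route is rejoined at 30.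

Step 17. Hydride may also add to the C6 enone carbonyl, or the two carbonyls may not be told apart cleanly. The fallback sets out from 27 and gives up chemoselectivity in the reduction. Excess LiBH(s-Bu)3 (THF, −78 → 0 °C) reduces both carbonyls, C3 still from the equatorial side, to the triol 9βH-drim-7-ene-3α,6,11-triol F2 (C6 configuration immaterial). MnO2 (CH2Cl2, rt) then re-oxidises only the allylic C6 alcohol, and the route is rejoined at 28.

**Further compounds**

F1 | step 13 | (R)-4-benzyl-3-[3,3-(ethylenedioxy)-6-oxo-9βH-driman-11-oyl]oxazolidin-2-one (5α-H, 8β-CH3, 10β-CH3) | O=C1OC[C@@H](Cc2ccccc2)N1C(=O)[C@@H]1[C@@H](C)CC(=O)[C@H]2C(C)(C)C3(OCCO3)CC[C@]12C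
F2 | step 17 | 9βH-drim-7-ene-3α,6,11-triol (C6 epimers) | OC[C@@H]1C(C)=CC(O)[C@H]2C(C)(C)[C@H](O)CC[C@]12C
F3 | step 18 | 3α-hydroxy-6-oxo-9βH-drim-7-en-11-yl trifluoromethanesulfonate | O=S(=O)(OC[C@@H]1C(C)=CC(=O)[C@H]2C(C)(C)[C@H](O)CC[C@]12C)C(F)(F)F
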